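All runs come from a simulation from invented constants; noise was put on by code.

An easy step first: what is asked is the double product after 2.0 min in three flasks that differ in their charge of coupling partner.

| setting | north-west | south-east | cedar | ash | elm |
|---|---|---|---|---|---|
| substrate | 6.7 × 10⁻⁴ M | 0.0020 M | 0.0010 M | 0.0010 M | 0.0010 M |
| coupling partner | 0.80 equiv | 0.80 equiv | 0.800 equiv | 2.00 equiv | 4.00 equiv |
| remark | run made earlier | run made earlier |  |  |  |
| time |  |  | 2.0 min | 2.0 min | 2.0 min |

| run | time / s | double product / % | single product / % | substrate / % |
|---|---|---|---|---|
| north-west | 10.0 | 0 | 11.4 | 78.4 |
| north-west | 15.0 | 0.5 | 14.4 | 72.1 |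
| north-west | 25.0 | 1.5 | 22.5 | 57.6 |
| north-west | 30.0 | 0 | 23.8 | 52.8 |
| north-west | 40.0 | 0 | 29.2 | 44.4 |
| south-east | 10.0 | 0 | 22.6 | 52.5 |
| south-east | 20.0 | 0.7 | 33.9 | 30.3 |
| south-east | 30.0 | 0 | 41.0 | 24.6 |
| south-east | 40.0 | 0 | 44.9 | 15.2 |

(scatter of a reading: 1 percentage point)

- a reading or a percentage of single product counts all its forms, free or not
- a reading of substrate is of its free form alone

- amount of double product at the end, in percent of the substrate charged, for each flask in turn (cedar, ash, elm)

Where did the substrate go? At 40.0 s in the south-east run, 15.2% is free substrate and 44.9% is single product, so 39.9% of the charge is missing. I read that as substrate held one to one by single product, which leaves 5.00% of free single product.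

How firm is that? It is a difference of readings that each scatter by 1 percentage point, so it is rough.

What does it give? A holding constant of 26200 M⁻¹, read from that one row. Its inverse, as a share of a 0.0010 M charge, is 3.81%. This is the release level: the free substrate at which half of the single product is free.

And how fast does a flask move toward it? Taking means over the first 10.0 s of the south-east run, I read a coupling constant of 21.6 M⁻¹ s⁻¹. With the partner as charged, that gives free substrate a starting lifetime by coupling of 0.966 min in cedar, 0.386 min in ash and 0.193 min in elm, shorter in elm than in ash and shorter in ash than in cedar. These hold for the start, and I reckon no arrival time from them.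

So what do I commit to? An order: cedar lowest, elm highest. The double readings reach 1.5% against a scatter of 1 point, so I put no number on the second coupling.

The forecast does, assuming “free single product couples at about half the substrate's rate”, and gives 3.3%, 28% and 69%.

The flasks give 1.05%, 12.9% and 40.6%, less than the forecast at each point.

    substrate + coupling partner → single product (k = 25.0 M⁻¹ s⁻¹)
    coupling partner + single product → double product (k = 5.43 M⁻¹ s⁻¹)
    substrate + single product ⇌ idle adduct, settled at all times (K = 35000 M⁻¹)

At 2.00 min cedar still has 12.0% of free substrate, more than the release level of 3.81%, and 9.21% of its 48.1% single product is free, the rest resting in the idle adduct (its resting state), while elm has 2.13%, less than that level, with 23.0% free of 40.1%. In cedar, the half-life of coupling partner at the asked time is 3.8 min by the substrate step against 23 min by the single-product step, after a ratio of their rates of 190 at 0.340 min.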